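The plan cuts ring B at C1–C2 and C3–C4. Because ring B shares its C4a–C8a edge with arene ring A, this leaves an o-quinodimethane whose exocyclic carbons are C1 (bearing the guaiacyl group) and C4. It also leaves a C2a–C2–C3–C3a chain that is a 5-alkoxybutenolide in disguise. One Diels–Alder reaction with the l-menthol-derived butenolide rebuilds ring B, sets C1 and C3 in the absolute sense, and leaves C2a (lactone carbonyl) and C3a (acetal) chemically distinct. The diene is released by fluoride from a racemic o-(trimethylsilylmethyl)benzhydryl acetate with benzyl-protected phenols. Base equilibration later inverts C2, and C2a alone is coumaroylated.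

Key step: step 8

Locants: tetralin numbering with the pendant guaiacyl group on C1. C2a and C3a are the exocyclic carbons on C2 and C3, and C4 is the benzylic CH2. Ring A is the fused arene and ring B the carbocycle C1–C4/C4a/C8a.

Assumption: compounds 1, 7, 11, 14 and 22 are taken as catalogue chemicals. The carbinol centre of 10 is deliberately racemic because it becomes sp2 in 17.

Step 1
Reactants: 1 6-bromovanillin (2-bromo-4-hydroxy-5-methoxybenzaldehyde)
Product: 2 4-(benzyloxy)-2-bromo-5-methoxybenzaldehyde
Conditions: BnBr, K2CO3, DMF, rt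
Reagents that add atoms: benzyl bromide, BrCc1ccccc1
Why: Williamson ether synthesis on the acidic phenol para to the formyl group is routine, and the benzyl ether withstands every later organometallic, fluoride, methoxide, hydride and dilute-acid step.

Step 2
Reactants: 2 4-(benzyloxy)-2-bromo-5-methoxybenzaldehyde
Product: 3 [4-(benzyloxy)-2-bromo-5-methoxyphenyl]methanol
Conditions: NaBH4, MeOH/THF, 0 °C
Reagents that add atoms: none
Why: Borohydride reduction of an aryl aldehyde is chemoselective, leaves the aryl bromide and the benzyl ether untouched, and creates no stereocentre.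

Step 3
Reactants: 3 [4-(benzyloxy)-2-bromo-5-methoxyphenyl]methanol
Product: 4 1-(benzyloxy)-5-bromo-4-(bromomethyl)-2-methoxybenzene
Conditions: PBr3, CH2Cl2, 0 °C; crude product used at once
Reagents that add atoms: phosphorus tribromide, BrP(Br)Br
Why: Alcohol-to-bromide conversion through the phosphite ester (SN2 by bromide) is fast for an electron-rich benzylic alcohol, and the labile bromide is carried on without chromatography.

Step 4
Reactants: 4 1-(benzyloxy)-5-bromo-4-(bromomethyl)-2-methoxybenzene
Product: 6 [4-(benzyloxy)-2-bromo-5-methoxybenzyl]trimethylsilane, via benzylic Grignard reagent 5 (not isolated)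
Conditions: Mg turnings, Me3SiCl, THF, 0 °C to rt, slow addition of 4 (Barbier mode)
Reagents that add atoms: chlorotrimethylsilane, C[Si](C)(C)Cl
Why: In this Barbier-type Grignard silylation magnesium inserts into the benzylic C–Br bond much faster than into the aryl C–Br bond, and the chlorosilane already present intercepts 5 before Wurtz coupling can take over.

Step 5
Reactants: 6 [4-(benzyloxy)-2-bromo-5-methoxybenzyl]trimethylsilane; 7 O-benzylvanillin (4-(benzyloxy)-3-methoxybenzaldehyde)
Product: 10 racemic [5-(benzyloxy)-4-methoxy-2-(trimethylsilylmethyl)phenyl][4-(benzyloxy)-3-methoxyphenyl]methyl acetate, via aryllithium 8 (not isolated), via lithium benzhydrolate 9 (not isolated)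
Conditions: n-BuLi, THF, −78 °C; 7, −78 °C; Ac2O, −78 to 0 °C; NaHCO3 work-up, filtration through Et3N-deactivated silica
Reagents that add atoms: acetic anhydride, CC(=O)OC(C)=O
Why: Bromine–lithium exchange outruns deprotonation at −78 °C, 1,2-addition of 8 to the aldehyde gives alkoxide 9, and acylation in the same flask avoids handling the ionisation-prone free benzhydrol and any alkoxide-induced silyl transfer; the new carbinol centre needs no control because step 8 erases it.

Step 6
Reactants: 11 furfural
Product: 13 5-hydroxyfuran-2(5H)-one (racemic hemiacetal), via furan endoperoxide 12 (not isolated)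
Conditions: O2, methylene blue (cat.), visible light, MeOH, rt
Reagents that add atoms: oxygen, O=O
Why: Dye-sensitised singlet-oxygen [4+2] addition to the furan gives endoperoxide 12, from which methanol removes the formyl carbon as its formate ester while the O–O bond opens to the hydroxybutenolide (furan photooxygenation).

Step 7
Reactants: 13 5-hydroxyfuran-2(5H)-one; 14 l-menthol
Product: 16 (5R)-5-(l-menthyloxy)furan-2(5H)-one, via C5-epimeric acetal mixture 15 (not isolated)
Conditions: camphorsulfonic acid (cat.), toluene, reflux, Dean–Stark trap; crystallisation from petroleum ether, mother liquor re-equilibrated with the acid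
Reagents that add atoms: none
Why: Acid-catalysed acetalisation of the cyclic hemiacetal gives both C5 epimers, which interconvert under the acid, and selective crystallisation of the (5R)-diastereomer sets the acetal stereocentre (crystallisation-driven diastereomer selection).

Step 8
Reactants: 10 racemic o-(trimethylsilylmethyl)benzhydryl acetate; 16 (5R)-5-(l-menthyloxy)furan-2(5H)-one
Product: 18 all-cis lactone acetal adduct (3R,3aR,9S,9aS)-7-(benzyloxy)-9-[4-(benzyloxy)-3-methoxyphenyl]-6-methoxy-3-(l-menthyloxy)-3a,4,9,9a-tetrahydronaphtho[2,3-c]furan-1(3H)-one (tetralin C1 S; C2 S; C3 R), via E-aryl o-quinodimethane 17 (not isolated)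
Conditions: CsF (dried, excess), 16 (excess, recovered), MeCN, rt to 40 °C, 10 added slowly by syringe pump; 18 purified to a single diastereomer
Reagents that add atoms: none
Why: Fluoride attacks silicon and the benzylic electron pair expels acetate through ring A (1,4-elimination), dearomatising ring A to diene 17, in which the aryl group takes the outer (E) position for steric reasons. Diene 17 then adds to the C=C bond of 16 in a concerted, suprafacial [4+2] cycloaddition driven by re-aromatisation of ring A; the closest known reactions are fluoride-triggered o-quinodimethane Diels–Alder reactions and Diels–Alder reactions of 5-alkoxybutenolides. Ring B closes as a six-membered carbocycle by intermolecular [4+2] annulation, C1–C2 and C3–C4 being made in one event, cis-fused to the lactone ring that 16 brings along. C3 is fixed by approach of the diene to the butenolide face opposite the menthyloxy group on C3a, C2 follows from suprafacial addition (cis to C3), and C1 follows from the E geometry of 17 combined with the endo placement of the lactone carbonyl (aryl cis to C2a). The regiochemistry (C1 to the lactone α-carbon) rests on the larger HOMO coefficient at the unsubstituted C4 terminus matching the β-carbon of the enoate, reinforced by sterics because the bulky terminus stays away from the acetal side. Slow addition into excess 16 keeps 17 dilute against dimerisation, and every minor exo, regio or facial isomer is a menthyl-tagged diastereomer that can be removed here.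

Step 9
Reactants: 18 all-cis lactone acetal adduct
Product: 20 methyl (1S,2R,3R)-7-(benzyloxy)-1-[4-(benzyloxy)-3-methoxyphenyl]-3-(dimethoxymethyl)-6-methoxy-1,2,3,4-tetrahydronaphthalene-2-carboxylate, via all-trans ester aldehyde 19 (not isolated)
Conditions: NaOMe (2 equiv), MeOH/THF, Ar, rt to 50 °C until the isomer composition no longer changes; then 0 °C, MsOH (2.2 equiv), HC(OMe)3, rt
Reagents that add atoms: sodium methoxide, [Na+].[O-]C; methanol, CO; trimethyl orthoformate, COC(OC)OC
Why: Methoxide attacks the lactone carbonyl C2a (transesterification of a pseudo-ester), the liberated hemiacetal collapses to the C3a aldehyde with loss of menthoxide, enolisation then equilibrates C2 (and, reversibly, C3) against the fixed C1 centre to the all-equatorial 1,2-trans-2,3-trans isomer 19 under thermodynamic control, and acid-catalysed acetalisation with orthoformate locks C3 and masks C3a in the same flask.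

Step 10
Reactants: 20 all-trans ester dimethyl acetal
Product: 21 [(1S,2R,3R)-7-(benzyloxy)-1-[4-(benzyloxy)-3-methoxyphenyl]-3-(dimethoxymethyl)-6-methoxy-1,2,3,4-tetrahydronaphthalen-2-yl]methanol
Conditions: LiAlH4, THF, 0 °C; Na2SO4·10H2O quench
Reagents that add atoms: none
Why: Hydride reduction of the ester with LiAlH4 gives the C2a primary alcohol while acetal and benzyl ethers are inert, and the non-acidic quench prevents cyclisation of the alcohol onto the acetal.

Step 11
Reactants: 21 C2a alcohol acetal; 22 (E)-4-(benzyloxy)cinnamic acid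
Product: 23 [(1S,2R,3R)-7-(benzyloxy)-1-[4-(benzyloxy)-3-methoxyphenyl]-3-(dimethoxymethyl)-6-methoxy-1,2,3,4-tetrahydronaphthalen-2-yl]methyl (E)-3-[4-(benzyloxy)phenyl]prop-2-enoate
Conditions: DCC, DMAP (cat.), CH2Cl2, 0 °C to rt
Reagents that add atoms: none
Why: Steglich esterification acylates the only free hydroxyl group under neutral conditions that spare the acetal and preserve the E alkene of 22.

Step 12
Reactants: 23 coumarate acetal
Product: 25 [(1S,2R,3R)-7-(benzyloxy)-1-[4-(benzyloxy)-3-methoxyphenyl]-3-(hydroxymethyl)-6-methoxy-1,2,3,4-tetrahydronaphthalen-2-yl]methyl (E)-3-[4-(benzyloxy)phenyl]prop-2-enoate, via C3a aldehyde 24 (not isolated)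
Conditions: 1 M HCl, THF, rt; then NaHCO3 to pH 7, NaBH4, 0 °C; NH4Cl quench
Reagents that add atoms: water, O
Why: Acid hydrolysis of the dimethyl acetal unveils aldehyde 24, which borohydride reduces far faster than the cinnamate ester, so that C3 (already in its favoured equatorial configuration) never meets base and acyl migration is held back by the low temperature and neutral pH.

Step 13
Reactants: 25 tri-O-benzyl ether of the target
Product: 26 target, [(1S,2R,3R)-7-hydroxy-1-(4-hydroxy-3-methoxyphenyl)-3-(hydroxymethyl)-6-methoxy-1,2,3,4-tetrahydronaphthalen-2-yl]methyl (E)-3-(4-hydroxyphenyl)prop-2-enoate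
Conditions: BCl3 (1 M in CH2Cl2), pentamethylbenzene, CH2Cl2, −78 °C; CHCl3/MeOH quench
Reagents that add atoms: none
Why: BCl3 coordinates the aryl benzyl ether oxygens and releases benzyl cations that pentamethylbenzene traps by Friedel–Crafts alkylation, a low-temperature debenzylation that leaves the cinnamate C=C (which hydrogenolysis would saturate), the ester and the aryl methyl ethers in place.

Compound list

1 | 6-bromovanillin (2-bromo-4-hydroxy-5-methoxybenzaldehyde) | COc1cc(C=O)c(Br)cc1O | starting material
2 | 4-(benzyloxy)-2-bromo-5-methoxybenzaldehyde | COc1cc(C=O)c(Br)cc1OCc1ccccc1 | intermediate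
3 | [4-(benzyloxy)-2-bromo-5-methoxyphenyl]methanol | COc1cc(CO)c(Br)cc1OCc1ccccc1 | intermediate
4 | 1-(benzyloxy)-5-bromo-4-(bromomethyl)-2-methoxybenzene | COc1cc(CBr)c(Br)cc1OCc1ccccc1 | intermediate
5 | [4-(benzyloxy)-2-bromo-5-methoxybenzyl]magnesium bromide | COc1cc(C[Mg]Br)c(Br)cc1OCc1ccccc1 | intermediate
6 | [4-(benzyloxy)-2-bromo-5-methoxybenzyl]trimethylsilane | COc1cc(C[Si](C)(C)C)c(Br)cc1OCc1ccccc1 | intermediate
7 | O-benzylvanillin (4-(benzyloxy)-3-methoxybenzaldehyde) | COc1cc(C=O)ccc1OCc1ccccc1 | starting material
8 | [5-(benzyloxy)-4-methoxy-2-(trimethylsilylmethyl)phenyl]lithium | COc1cc(C[Si](C)(C)C)c([Li])cc1OCc1ccccc1 | intermediate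
9 | lithium benzhydrolate from 8 and 7 (racemic) | COc1cc(C[Si](C)(C)C)c(cc1OCc1ccccc1)C([O-])c1ccc(OCc2ccccc2)c(OC)c1.[Li+] | intermediate
10 | racemic o-(trimethylsilylmethyl)benzhydryl acetate | COc1cc(C[Si](C)(C)C)c(cc1OCc1ccccc1)C(OC(C)=O)c1ccc(OCc2ccccc2)c(OC)c1 | intermediate
11 | furfural | O=Cc1ccco1 | starting material
12 | furfural 2,5-endoperoxide | O=CC12C=CC(OO1)O2 | intermediate
13 | 5-hydroxyfuran-2(5H)-one (racemic) | O=C1C=CC(O)O1 | intermediate
14 | l-menthol, (1R,2S,5R) | C[C@@H]1CC[C@H]([C@@H](C1)O)C(C)C | starting material
15 | 5-(l-menthyloxy)furan-2(5H)-one, C5-epimer mixture | O=C1C=CC(O1)O[C@@H]2C[C@H](C)CC[C@H]2C(C)C | intermediate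
16 | (5R)-5-(l-menthyloxy)furan-2(5H)-one | O=C1C=C[C@@H](O1)O[C@@H]2C[C@H](C)CC[C@H]2C(C)C | intermediate
17 | E-aryl o-quinodimethane (aryl on C1 anti to C4a) | C=C1C=C(OC)C(OCc2ccccc2)=C/C1=C\c1ccc(OCc2ccccc2)c(OC)c1 | intermediate
18 | all-cis lactone acetal adduct (aryl, C2a and C3a on one face of ring B; menthyloxy anti to C4 on the lactone) | COc1cc([C@H]2c3cc(OCc6ccccc6)c(OC)cc3C[C@@H]4[C@H]2C(=O)O[C@H]4O[C@@H]5C[C@H](C)CC[C@H]5C(C)C)ccc1OCc1ccccc1 | intermediate
19 | all-trans (1S,2R,3R) methyl ester C3a aldehyde | COc1cc([C@H]2c3cc(OCc4ccccc4)c(OC)cc3C[C@@H](C=O)[C@@H]2C(=O)OC)ccc1OCc1ccccc1 | intermediate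
20 | all-trans (1S,2R,3R) methyl ester dimethyl acetal | COc1cc([C@H]2c3cc(OCc4ccccc4)c(OC)cc3C[C@@H](C(OC)OC)[C@@H]2C(=O)OC)ccc1OCc1ccccc1 | intermediate
21 | (1S,2R,3R) C2a alcohol dimethyl acetal | COc1cc([C@H]2c3cc(OCc4ccccc4)c(OC)cc3C[C@@H](C(OC)OC)[C@@H]2CO)ccc1OCc1ccccc1 | intermediate
22 | (E)-4-(benzyloxy)cinnamic acid | OC(=O)/C=C/c1ccc(OCc2ccccc2)cc1 | starting material
23 | C2a (E)-4-(benzyloxy)cinnamate dimethyl acetal | COc1cc([C@H]2c3cc(OCc4ccccc4)c(OC)cc3C[C@@H](C(OC)OC)[C@@H]2COC(=O)/C=C/c2ccc(OCc3ccccc3)cc2)ccc1OCc1ccccc1 | intermediate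
24 | C2a (E)-4-(benzyloxy)cinnamate C3a aldehyde | COc1cc([C@H]2c3cc(OCc4ccccc4)c(OC)cc3C[C@@H](C=O)[C@@H]2COC(=O)/C=C/c2ccc(OCc3ccccc3)cc2)ccc1OCc1ccccc1 | intermediate
25 | tri-O-benzyl ether of the target | COc1cc([C@H]2c3cc(OCc4ccccc4)c(OC)cc3C[C@@H](CO)[C@@H]2COC(=O)/C=C/c2ccc(OCc3ccccc3)cc2)ccc1OCc1ccccc1 | intermediate
26 | CNP0403384.1, (1S,2R,3R) | COc1cc([C@H]2c3cc(O)c(OC)cc3C[C@@H](CO)[C@@H]2COC(=O)/C=C/c2ccc(O)cc2)ccc1O | target

Total step count: 13 steps.
Longest linear sequence: 11 steps (steps 1–5 and 8–13, from 6-bromovanillin). Steps 6–7 form a two-step side branch.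

Steps most likely to fail

1. Step 8. The transient diene may dimerise or oligomerise faster than it adds to the substituted, only moderately reactive butenolide. The endo or regiochemical preference may also be weak, or fluoride and acetate may epimerise the acetal carbon of the dienophile. An exo adduct would be especially harmful, because the equilibration of step 9 would carry it into the enantiomeric series. This is why 18 has to be a single diastereomer.
Fallback (sets out from 7 and 16, comes back at 20): ring B is assembled stepwise by anionic and cationic bond formation instead of by cycloaddition. Aldehyde 7 is converted with PhSH and BF3·OEt2 at 0 °C into the bis(phenylthio)acetal F1. Its lithio derivative (n-BuLi, THF, −78 °C) adds 1,4 to 16 anti to the menthyloxy group, making C3–C4. The lactone enolate is then trapped with a second portion of 7 in an aldol reaction trans to the new substituent, making C1–C2 and giving the tandem adduct F2. Bu3SnH with AIBN in hot toluene removes both phenylthio groups to give the benzyl lactone carbinol F3. TFA in CH2Cl2 at 0 °C ionises the carbinol, and ring A closes C1–C8a para to its methoxy group (Friedel–Crafts alkylation, aryl trans to C2a). This gives the trans-fused lactone acetal F4, which already has the C2 configuration of the target and is taken through the conditions of step 9 to 20.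

2. Step 9. Equilibration at C2 may stay incomplete. The free aldehyde may degrade during the long exposure to methoxide, or the open form may close again to a pseudo-ester, so that the two carbons lose their distinction in the hydride reduction.
Fallback (sets out from 18, comes back at 20): the order of events is reversed so that no free aldehyde ever meets base. The pseudo-ester is opened by acid-catalysed methanolysis with simultaneous acetalisation (HC(OMe)3, MeOH, H2SO4 cat., reflux), giving the all-cis ester dimethyl acetal F5 with C3 locked. In F5 only C2 is acidic, and NaOMe in refluxing MeOH epimerises that single centre to 20.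

3. Step 13. The threefold Lewis-acid debenzylation may be accompanied by loss of guaiacyl methyl ethers, ester cleavage or acyl migration to the C3a hydroxyl group.
Fallback (sets out from 21, comes back at 26): the benzyl groups are removed before the alkene is introduced, and no protecting group is used afterwards. Hydrogenolysis of 21 (H2, Pd/C, EtOAc, solid NaHCO3) gives the bisphenol alcohol acetal F6. A chemoselective Mitsunobu esterification with unprotected (E)-p-coumaric acid (PPh3, DIAD, THF, 0 °C to rt) follows, in which the carboxylic acid is the far better pronucleophile than the phenols, and gives the free-phenol coumarate acetal F7. Aqueous HCl in THF releases the free-phenol aldehyde F8, which is reduced with NaBH4 at low temperature directly to 26.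

Further compounds
F1 | step 8 | 4-(benzyloxy)-3-methoxybenzaldehyde bis(phenylthio)acetal | COc1cc(C(Sc2ccccc2)Sc2ccccc2)ccc1OCc1ccccc1
F2 | step 8 | tandem conjugate addition–aldol adduct (C4 anti to menthyloxy, C1 trans to C4, carbinol centre undefined) | COc1cc(C(Sc2ccccc2)(Sc2ccccc2)[C@@H]5[C@@H](C(O)c3ccc(OCc4ccccc4)c(OC)c3)C(=O)O[C@H]5O[C@@H]6C[C@H](C)CC[C@H]6C(C)C)ccc1OCc1ccccc1
F3 | step 8 | desulfurised trans-α-(aryl-hydroxymethyl)-β-benzyl menthyloxy lactone | COc1cc(C[C@@H]5[C@@H](C(O)c3ccc(OCc4ccccc4)c(OC)c3)C(=O)O[C@H]5O[C@@H]6C[C@H](C)CC[C@H]6C(C)C)ccc1OCc1ccccc1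
F4 | step 8 | trans-fused lactone acetal (C2 epimer of 18) | COc1cc([C@H]2c3cc(OCc6ccccc6)c(OC)cc3C[C@@H]4[C@@H]2C(=O)O[C@H]4O[C@@H]5C[C@H](C)CC[C@H]5C(C)C)ccc1OCc1ccccc1
F5 | step 9 | all-cis methyl ester dimethyl acetal (C2 epimer of 20) | COc1cc([C@H]2c3cc(OCc4ccccc4)c(OC)cc3C[C@@H](C(OC)OC)[C@H]2C(=O)OC)ccc1OCc1ccccc1
F6 | step 13 | bisphenol C2a alcohol dimethyl acetal | COc1cc([C@H]2c3cc(O)c(OC)cc3C[C@@H](C(OC)OC)[C@@H]2CO)ccc1O
F7 | step 13 | free-phenol C2a p-coumarate dimethyl acetal | COc1cc([C@H]2c3cc(O)c(OC)cc3C[C@@H](C(OC)OC)[C@@H]2COC(=O)/C=C/c2ccc(O)cc2)ccc1O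
F8 | step 13 | free-phenol C2a p-coumarate C3a aldehyde | COc1cc([C@H]2c3cc(O)c(OC)cc3C[C@@H](C=O)[C@@H]2COC(=O)/C=C/c2ccc(O)cc2)ccc1O
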